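## Retrosynthetic overview

1. Ring C (the butenolide) is closed last: target 24 comes from lactol 23 by loss of water, and 23 is the ring-closed form of a (Z)-γ-keto acid.
2. Key bond, masked ketone carbon to acrylate β-carbon: Weinreb amide 15 plus the (Z)-β-magnesiated α-(hydroxymethyl)acrylate 20, a β-acylvinyl anion (sp2 homoenolate equivalent) made from iodo acid 19 (from methyl propiolate, formaldehyde and iodide).
3. Diene: 15 from dienyl triflate 13 and alkyl-9-BBN 14 (B-alkyl Suzuki–Miyaura); 13 from (S)-citronellic acid 8 by oxidation of the (E)-methyl group, then γ-deprotonation and O-triflation. The stereocentre is bought.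
4. Bis-furan 7 from 3,4-dibromofuran 3 and 3-(bromomethyl)furan 2 (Negishi), then vinylation.
5. Ring order: furan rings A and B are bought intact; ring C is the only ring made (steps 10 and 11). No protecting groups are used.

Assumption: the target is the (S), 4E,6E, exocyclic-Z isomer exactly as drawn; (S)-citronellic acid of at least 98% ee, 3,4-dibromofuran, furan-3-ylmethanol and methyl propiolate are purchased.

## Route

Step 1
Reactants: 1 furan-3-ylmethanol
Product: 2 3-(bromomethyl)furan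
Conditions: PBr3 (0.4 equiv), pyridine (cat.), Et2O, −10 °C; used at once as an Et2O solution
Reagents that add atoms: phosphorus tribromide, BrP(Br)Br
Why: Bromination of a primary furylmethyl alcohol with PBr3 is standard; the labile bromide is not stored.

Step 2
Reactants: 3 3,4-dibromofuran; 2 3-(bromomethyl)furan
Product: 6 3-bromo-4-(furan-3-ylmethyl)furan, via furyllithium 4 (not isolated), via furylzinc chloride 5 (not isolated)
Conditions: n-BuLi (1.0 equiv), Et2O, −78 °C; ZnCl2, THF, −78 → 0 °C; then 2, Pd(PPh3)4 (3 mol%), 0 °C → rt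
Reagents that add atoms: none
Why: Mono bromine–lithium exchange of the dibromofuran at −78 °C, transmetalation to zinc and Negishi coupling, in which zerovalent palladium inserts into the furylmethyl C–Br bond far faster than into the electron-rich 3-bromofuran C–Br bond.

Step 3
Reactants: 6 3-bromo-4-(furan-3-ylmethyl)furan
Product: 7 3-ethenyl-4-(furan-3-ylmethyl)furan
Conditions: vinylboronic acid pinacol ester (1.5 equiv), Pd(OAc)2 (3 mol%), SPhos (6 mol%), K3PO4, dioxane/H2O 5:1, 80 °C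
Reagents that add atoms: 2-ethenyl-4,4,5,5-tetramethyl-1,3,2-dioxaborolane, C=CB1OC(C)(C)C(C)(C)O1
Why: Suzuki–Miyaura vinylation of a heteroaryl bromide with an electron-rich biaryl phosphine; the vinylfuran is used promptly.

Step 4
Reactants: 8 (3S)-3,7-dimethyloct-6-enoic acid
Product: 9 (3S)-N-methoxy-N,3,7-trimethyloct-6-enamide
Conditions: MeNH(OMe)·HCl, EDC·HCl, DMAP (cat.), Et3N, CH2Cl2, 0 °C → rt
Reagents that add atoms: N,O-dimethylhydroxylamine hydrochloride, CNOC.Cl
Why: Carbodiimide amide coupling gives the Weinreb amide; the purchased (S) stereocentre is β to the carbonyl and is not touched here or later.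

Step 5
Reactants: 9 (3S)-N-methoxy-N,3,7-trimethyloct-6-enamide
Product: 11 (3S,6E)-N-methoxy-N,3,7-trimethyl-8-oxooct-6-enamide, via allylic alcohol 10 (not isolated)
Conditions: SeO2 (10 mol%), salicylic acid (10 mol%), t-BuOOH (3 equiv), CH2Cl2, rt; crude, then MnO2, CH2Cl2, rt
Reagents that add atoms: tert-butyl hydroperoxide, CC(C)(C)OO; selenium dioxide, O=[Se]=O
Why: Selenium dioxide allylic oxidation (ene reaction, then 2,3-sigmatropic shift) attacks the (E)-methyl group of a gem-dimethyl trisubstituted alkene; MnO2 converges the alcohol/aldehyde mixture to the (E)-enal.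

Step 6
Reactants: 11 (3S,6E)-N-methoxy-N,3,7-trimethyl-8-oxooct-6-enamide
Product: 13 (1E,3E,6S)-8-[methoxy(methyl)amino]-2,6-dimethyl-8-oxoocta-1,3-dien-1-yl trifluoromethanesulfonate, via potassium dienolate 12 (not isolated)
Conditions: KN(SiMe3)2 (1.1 equiv), THF, −78 °C; PhNTf2 (1.2 equiv), −78 → −30 °C
Reagents that add atoms: N-phenylbis(trifluoromethanesulfonimide), FC(F)(F)S(=O)(=O)N(c1ccccc1)S(=O)(=O)C(F)(F)F
Why: γ-Deprotonation of the enal (far more acidic than the amide α-CH2) and O-triflation of the vinylogous enolate; the s-trans enal gives the 1E enol triflate and allylic 1,3-strain against the α-methyl group forces the new 3,4-double bond to be E.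

Step 7
Reactants: 7 3-ethenyl-4-(furan-3-ylmethyl)furan; 13 (1E,3E,6S)-8-[methoxy(methyl)amino]-2,6-dimethyl-8-oxoocta-1,3-dien-1-yl trifluoromethanesulfonate
Product: 15 (3S,5E,7E)-10-[4-(furan-3-ylmethyl)furan-3-yl]-N-methoxy-N,3,7-trimethyldeca-5,7-dienamide, via alkylborane 14 (not isolated)
Conditions: 7, 9-BBN (1.1 equiv), THF, rt; then 13, PdCl2(dppf) (5 mol%), AsPh3 (10 mol%), K3PO4 (aq.), DMF, rt
Reagents that add atoms: none
Why: Anti-Markovnikov hydroboration of the vinylfuran followed by B-alkyl Suzuki–Miyaura coupling, which replaces the triflate with retention of alkene geometry and so fixes the 5E,7E-diene.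

Step 8
Reactants: 16 methyl propiolate
Product: 18 methyl (2Z)-2-(hydroxymethyl)-3-iodoprop-2-enoate, via magnesium iodoallenolate 17 (not isolated)
Conditions: MgI2 (1.2 equiv), CH2O (monomeric, from cracked paraformaldehyde, 1.5 equiv), CH2Cl2, −20 → 0 °C
Reagents that add atoms: magnesium iodide, [Mg+2].[I-].[I-]; formaldehyde, C=O
Why: Iodide conjugate addition to the ynoate and aldol trapping of the allenolate (β-iodo Morita–Baylis–Hillman-type reaction), which at or below 0 °C gives the kinetic (Z)-isomer with iodine cis to the ester.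

Step 9
Reactants: 18 methyl (2Z)-2-(hydroxymethyl)-3-iodoprop-2-enoate
Product: 19 (2Z)-2-(hydroxymethyl)-3-iodoprop-2-enoic acid
Conditions: LiOH (1.5 equiv), THF/H2O, 0 °C; then 1 M HCl to pH 2
Reagents that add atoms: lithium hydroxide, [Li+].[OH-]
Why: Cold saponification of a (Z)-β-iodoacrylate proceeds without loss of alkene geometry.

Step 10
Reactants: 15 (3S,5E,7E)-10-[4-(furan-3-ylmethyl)furan-3-yl]-N-methoxy-N,3,7-trimethyldeca-5,7-dienamide; 19 (2Z)-2-(hydroxymethyl)-3-iodoprop-2-enoic acid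
Product: 23 5-hydroxy-3-(hydroxymethyl)-5-[(2S,4E,6E)-9-[4-(furan-3-ylmethyl)furan-3-yl]-2,6-dimethylnona-4,6-dien-1-yl]furan-2(5H)-one (both epimers at the lactol carbon), via vinylmagnesium reagent 20 (not isolated), via tetrahedral adduct 21 (not isolated), via keto acid 22 (not isolated)
Conditions: 19 (1.5 equiv), MeMgCl (2.0 equiv per 19), THF, −30 °C; i-PrMgCl·LiCl (1.05 equiv per 19), −40 °C, 1 h; then 15, −40 → 0 °C; 1 M HCl, 0 °C
Reagents that add atoms: none
Why: Proposed new method: double deprotonation of 19 and iodine–magnesium exchange should give a configurationally stable (Z)-β-magnesio acrylate whose acid and alcohol are masked as magnesium salts, so the normally electrophilic β-carbon adds to the amide carbonyl, the chelated adduct stops over-addition, and acid work-up releases the (Z)-γ-keto acid, which closes to the lactol; the closest known reactions are acylations of (Z)-3-magnesiated enoate esters, carbonyl additions of lithium (Z)-3-lithioacrylate and the Weinreb ketone synthesis, and the only new stereocentre (the lactol carbon) is removed in step 11.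

Step 11
Reactants: 23 5-hydroxy-3-(hydroxymethyl)-5-[(2S,4E,6E)-9-[4-(furan-3-ylmethyl)furan-3-yl]-2,6-dimethylnona-4,6-dien-1-yl]furan-2(5H)-one
Product: 24 (5Z)-5-[(2S,4E,6E)-9-[4-(furan-3-ylmethyl)furan-3-yl]-2,6-dimethylnona-4,6-dien-1-ylidene]-3-(hydroxymethyl)furan-2(5H)-one
Conditions: TsOH·H2O (5 mol%), 4 Å MS, benzene, 60 °C
Reagents that add atoms: none
Why: Acid-catalysed dehydration of a 5-hydroxybutenolide (pseudo acid) through the oxygen-stabilised furanyl cation gives the alkylidenebutenolide as the thermodynamically preferred (Z)-isomer; the primary alcohol cannot ionise and the adjacent stereocentre is not involved.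

## Compound list

1 | furan-3-ylmethanol | OCc1ccoc1 | starting material
2 | 3-(bromomethyl)furan | BrCc1ccoc1 | intermediate
3 | 3,4-dibromofuran | Brc1cocc1Br | starting material
4 | (4-bromofuran-3-yl)lithium | [Li]c1cocc1Br | intermediate
5 | (4-bromofuran-3-yl)zinc chloride | Cl[Zn]c1cocc1Br | intermediate
6 | 3-bromo-4-(furan-3-ylmethyl)furan | Brc1cocc1Cc1ccoc1 | intermediate
7 | 3-ethenyl-4-(furan-3-ylmethyl)furan | C=Cc1cocc1Cc1ccoc1 | intermediate
8 | (3S)-3,7-dimethyloct-6-enoic acid, (S)-citronellic acid | OC(=O)C[C@@H](C)CCC=C(C)C | starting material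
9 | (3S)-N-methoxy-N,3,7-trimethyloct-6-enamide | CON(C)C(=O)C[C@@H](C)CCC=C(C)C | intermediate
10 | (3S,6E)-8-hydroxy-N-methoxy-N,3,7-trimethyloct-6-enamide | CON(C)C(=O)C[C@@H](C)CC/C=C(\C)CO | intermediate
11 | (3S,6E)-N-methoxy-N,3,7-trimethyl-8-oxooct-6-enamide | CON(C)C(=O)C[C@@H](C)CC/C=C(\C)C=O | intermediate
12 | potassium (1E,3E,6S)-8-[methoxy(methyl)amino]-2,6-dimethyl-8-oxoocta-1,3-dien-1-olate | CON(C)C(=O)C[C@@H](C)C/C=C/C(C)=C/[O-].[K+] | intermediate
13 | (1E,3E,6S)-8-[methoxy(methyl)amino]-2,6-dimethyl-8-oxoocta-1,3-dien-1-yl trifluoromethanesulfonate | CON(C)C(=O)C[C@@H](C)C/C=C/C(C)=C/OS(=O)(=O)C(F)(F)F | intermediate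
14 | 9-{2-[4-(furan-3-ylmethyl)furan-3-yl]ethyl}-9-borabicyclo[3.3.1]nonane | B1(CCc2cocc2Cc2ccoc2)C2CCCC1CCC2 | intermediate
15 | (3S,5E,7E)-10-[4-(furan-3-ylmethyl)furan-3-yl]-N-methoxy-N,3,7-trimethyldeca-5,7-dienamide | CON(C)C(=O)C[C@@H](C)C/C=C/C(C)=C/CCc1cocc1Cc1ccoc1 | intermediate
16 | methyl propiolate | COC(=O)C#C | starting material
17 | iodomagnesium 3-iodo-1-methoxypropa-1,2-dien-1-olate | COC(O[Mg]I)=C=CI | intermediate
18 | methyl (2Z)-2-(hydroxymethyl)-3-iodoprop-2-enoate | COC(=O)/C(CO)=C\I | intermediate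
19 | (2Z)-2-(hydroxymethyl)-3-iodoprop-2-enoic acid | OC(=O)/C(CO)=C\I | intermediate
20 | chloromagnesium (2Z)-3-(chloromagnesio)-2-[(chloromagnesiooxy)methyl]prop-2-enoate | Cl[Mg]/C=C(/CO[Mg]Cl)C(=O)O[Mg]Cl | intermediate
21 | tris(chloromagnesium) salt of the tetrahedral N-methoxy-N-methyl hemiaminal adduct of 20 and 15 | CON(C)C(O[Mg]Cl)(C[C@@H](C)C/C=C/C(C)=C/CCc1cocc1Cc1ccoc1)/C=C(/CO[Mg]Cl)C(=O)O[Mg]Cl | intermediate
22 | (2Z,6S,8E,10E)-13-[4-(furan-3-ylmethyl)furan-3-yl]-2-(hydroxymethyl)-6,10-dimethyl-4-oxotrideca-2,8,10-trienoic acid | OC(=O)/C(CO)=C\C(=O)C[C@@H](C)C/C=C/C(C)=C/CCc1cocc1Cc1ccoc1 | intermediate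
23 | 5-hydroxy-3-(hydroxymethyl)-5-[(2S,4E,6E)-9-[4-(furan-3-ylmethyl)furan-3-yl]-2,6-dimethylnona-4,6-dien-1-yl]furan-2(5H)-one | OCC1=CC(O)(C[C@@H](C)C/C=C/C(C)=C/CCc2cocc2Cc2ccoc2)OC1=O | intermediate
24 | (5Z)-5-[(2S,4E,6E)-9-[4-(furan-3-ylmethyl)furan-3-yl]-2,6-dimethylnona-4,6-dien-1-ylidene]-3-(hydroxymethyl)furan-2(5H)-one | CC(/C=C/C[C@H](C)/C=C1/C=C(CO)C(=O)O1)=C\CCc1cocc1Cc1ccoc1 | target

## Step count and risks

Total: 11 steps. Longest linear sequence: 6 steps (8 → 9 → 11 → 13 → 15 → 23 → 24; the bis-furan branch from 1 is also 6).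

Most likely to fail:

Step 10 (key coupling). The trimagnesiated reagent may be too unreactive towards the amide or may be protonated by it. The fallback sets out from 15 and comes back at 24, skipping 23 and step 11. Reduction of 15 with i-Bu2AlH (THF, −78 °C) gives (3S,5E,7E)-10-[4-(furan-3-ylmethyl)furan-3-yl]-3,7-dimethyldeca-5,7-dienal F1. Nonafluorobutanesulfonyl fluoride and phosphazene base P2-Et (DMF, 0 °C → rt) convert F1 through the alkenyl nonaflate (3S,5E,7E)-10-[4-(furan-3-ylmethyl)furan-3-yl]-3,7-dimethyldeca-1,5,7-trien-1-yl nonafluorobutane-1-sulfonate F2 into the terminal alkyne 3-[(3E,5E,8S)-4,8-dimethyldeca-3,5-dien-9-yn-1-yl]-4-(furan-3-ylmethyl)furan F3, with no change in carbon count. Sonogashira coupling of F3 with 19 (PdCl2(PPh3)2, CuI, Et3N, MeCN, rt) and 5-exo-dig lactonisation in the same flask gives 24.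

Step 6 (dienyl triflate). The dienolate may give E/Z mixtures, self-condense, or the triflate may be too labile. The fallback sets out from 11 and 7 and comes back at 15. KOt-Bu then ClP(O)(OEt)2 (THF, −78 °C) turns 11 into diethyl (1E,3E,6S)-8-[methoxy(methyl)amino]-2,6-dimethyl-8-oxoocta-1,3-dien-1-yl phosphate F6. Hydroboration of 7 (9-BBN, then NaBO3·4H2O) gives 2-[4-(furan-3-ylmethyl)furan-3-yl]ethan-1-ol F7. CBr4/PPh3 gives 3-(2-bromoethyl)-4-(furan-3-ylmethyl)furan F8, and Mg in THF gives {2-[4-(furan-3-ylmethyl)furan-3-yl]ethyl}magnesium bromide F9. Slow addition of F9 to F6 with Fe(acac)3 (5 mol%) in THF at −20 °C (iron-catalysed Kumada coupling of a dienyl phosphate, fast enough to spare the amide) gives 15.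

Step 11 (dehydration). Acid may damage the furans or isomerise the open keto acid towards a furan by-product. The fallback sets out from 23 and comes back at 24. Trifluoroacetic anhydride (2.5 equiv) and Et3N (CH2Cl2, −20 °C → rt) give the bis(trifluoroacetate) [5-[(2S,4E,6E)-9-[4-(furan-3-ylmethyl)furan-3-yl]-2,6-dimethylnona-4,6-dien-1-yl]-2-oxo-5-(trifluoroacetoxy)-2,5-dihydrofuran-3-yl]methyl trifluoroacetate F4. F4 eliminates under the basic conditions to [(5Z)-5-[(2S,4E,6E)-9-[4-(furan-3-ylmethyl)furan-3-yl]-2,6-dimethylnona-4,6-dien-1-ylidene]-2-oxo-2,5-dihydrofuran-3-yl]methyl trifluoroacetate F5. NaHCO3 in aqueous MeOH at 0 °C cleaves the primary trifluoroacetate to give 24.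

## Further compounds

F1 | step 10 | (3S,5E,7E)-10-[4-(furan-3-ylmethyl)furan-3-yl]-3,7-dimethyldeca-5,7-dienal | O=CC[C@@H](C)C/C=C/C(C)=C/CCc1cocc1Cc1ccoc1
F2 | step 10 | (3S,5E,7E)-10-[4-(furan-3-ylmethyl)furan-3-yl]-3,7-dimethyldeca-1,5,7-trien-1-yl nonafluorobutane-1-sulfonate (E/Z mixture at C1) | FC(F)(F)C(F)(F)C(F)(F)C(F)(F)S(=O)(=O)OC=C[C@@H](C)C/C=C/C(C)=C/CCc1cocc1Cc1ccoc1
F3 | step 10 | 3-[(3E,5E,8S)-4,8-dimethyldeca-3,5-dien-9-yn-1-yl]-4-(furan-3-ylmethyl)furan | C#C[C@@H](C)C/C=C/C(C)=C/CCc1cocc1Cc1ccoc1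
F4 | step 11 | [5-[(2S,4E,6E)-9-[4-(furan-3-ylmethyl)furan-3-yl]-2,6-dimethylnona-4,6-dien-1-yl]-2-oxo-5-(trifluoroacetoxy)-2,5-dihydrofuran-3-yl]methyl trifluoroacetate | FC(F)(F)C(=O)OCC1=CC(OC(=O)C(F)(F)F)(C[C@@H](C)C/C=C/C(C)=C/CCc2cocc2Cc2ccoc2)OC1=O
F5 | step 11 | [(5Z)-5-[(2S,4E,6E)-9-[4-(furan-3-ylmethyl)furan-3-yl]-2,6-dimethylnona-4,6-dien-1-ylidene]-2-oxo-2,5-dihydrofuran-3-yl]methyl trifluoroacetate | CC(/C=C/C[C@H](C)/C=C1/C=C(COC(=O)C(F)(F)F)C(=O)O1)=C\CCc1cocc1Cc1ccoc1
F6 | step 6 | diethyl (1E,3E,6S)-8-[methoxy(methyl)amino]-2,6-dimethyl-8-oxoocta-1,3-dien-1-yl phosphate | CON(C)C(=O)C[C@@H](C)C/C=C/C(C)=C/OP(=O)(OCC)OCC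
F7 | step 6 | 2-[4-(furan-3-ylmethyl)furan-3-yl]ethan-1-ol | OCCc1cocc1Cc1ccoc1
F8 | step 6 | 3-(2-bromoethyl)-4-(furan-3-ylmethyl)furan | BrCCc1cocc1Cc1ccoc1
F9 | step 6 | {2-[4-(furan-3-ylmethyl)furan-3-yl]ethyl}magnesium bromide | Br[Mg]CCc1cocc1Cc1ccoc1
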